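**Assumption (one line):** silyl, allyl, Boc/nosyl and acetal groups are treated as protecting groups and the crotylborane, ylide, formaldehyde, methanol and acetic anhydride as reagents; locants used below are C1 lactam C=O, C2 CHOH, C3/C4 CH2, C5 quaternary C bearing C21H2O, C6 CH, C7 NCH2 on C6, C8 quaternary C bearing C1, C9=C10, C11/C12 CH2 (C12 on C6), C13 CH2, C14 CH–C22O2Me, C15 CH, C16/C17 CH2 (C17 on C10), C18 CH(C20H3), C19 NCH2.

## Retrosynthetic overview

1. Target ⇐ methanolysis/acetylation of a temporary C22(=O)–O–C21 lactone; ring D (lactam) ⇐ oxidation of a carbinolamine; ring E (nine-membered) ⇐ intramolecular Mitsunobu N-alkylation of a nosylamide (N–C7).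
2. Ring C, both quaternary carbons (C5, C8) and the C9=C10 alkene ⇐ intramolecular (4+3) cycloaddition of an oxyallyl cation (C5–C6–C12) with a diene (C8=C9–C10=C11); the two halves are joined just before through the C22–O–C21 ester.
3. West fragment 12 (rings A and B) ⇐ endo Diels–Alder of a 2-silyloxycyclopentadiene with 2-bromocyclopentenone, ozonolysis (C22 acid, C1 aldehyde), loss of HBr, methylenation.
4. East fragment 25 ⇐ 5-oxohexanal, (Z)-crotylboration (C2/C18), nosylamide at C19, α-chlorination and hydroxymethylation at C5.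
5. Ring order: B and A → C (plus temporary lactone) → E → D.

## Route

**Step 1**
Reactants: 1 cyclopent-2-en-1-one
Product: 2 tert-butyl(cyclopenta-1,4-dien-1-yloxy)dimethylsilane
Conditions: TBSOTf, Et3N, Et2O, 0 °C; used crude at once
Reagents that add atoms: tert-butyldimethylsilyl triflate, CC(C)(C)[Si](C)(C)OS(=O)(=O)C(F)(F)F
Why: soft enolisation and O-silylation at the α′-carbon (silyl dienol ether formation) gives the cross-conjugated 2-silyloxydiene; no stereocentre is formed.

**Step 2**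
Reactants: 1 cyclopent-2-en-1-one
Product: 4 2-bromocyclopent-2-en-1-one, via trans-2,3-dibromocyclopentanone 3 (not isolated)
Conditions: Br2, CH2Cl2, 0 °C; then Et3N, 0 °C
Reagents that add atoms: bromine, BrBr
Why: bromine addition followed by E1cB loss of HBr (α-bromination of an enone) gives a reactive dienophile that carries the later C9 leaving group; no stereocentre remains.

**Step 3**
Reactants: 2 tert-butyl(cyclopenta-1,4-dien-1-yloxy)dimethylsilane; 4 2-bromocyclopent-2-en-1-one
Product: 5 endo-2-bromo-8-(TBS-oxy)tricyclo[5.2.1.0(2,6)]dec-8-en-3-one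
Conditions: Corey o-tolyl-oxazaborolidinium triflimide (20 mol %), CH2Cl2, −78 → −40 °C
Reagents that add atoms: none
Why: catalytic enantioselective Diels–Alder reaction in which the endo rule puts the cyclopentanone ring (ring B) syn to the silyloxy-etheno bridge, the "para" orientation puts the OSi carbon (C22) on the bridgehead next to C15, and the chiral Lewis acid (enantiomer chosen to give 5) fixes C8, C9, C14 and C15.

**Step 4**
Reactants: 5 endo Diels–Alder adduct
Product: 7 all-cis 3a-bromo-3-formyl-4-oxooctahydropentalene-1-carboxylic acid, via methoxy hydroperoxide silyl ester 6 (not isolated)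
Conditions: O3 (1 equiv), CH2Cl2/MeOH, −78 °C; Me2S, −78 °C → rt; aqueous work-up
Reagents that add atoms: ozone, [O-][O+]=O
Why: ozonolysis of the only electron-rich alkene, the silyl enol ether, gives the acid at the silyloxy carbon (C22) and the aldehyde at the CH carbon (C1), so the two termini are differentiated and stay cis to ring B.

**Step 5**
Reactants: 7 bromo keto aldehyde acid
Product: 8 (1R,6aR)-3-formyl-4-oxo-1,2,4,5,6,6a-hexahydropentalene-1-carboxylic acid
Conditions: Et3N (2.2 equiv), CH2Cl2, 0 °C; work-up at pH 3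
Reagents that add atoms: none
Why: E1cB dehydrobromination in which the aldehyde enolate at C8 expels the tertiary bromide on C9, giving C8=C9 regiospecifically while C14 and C15 are untouched.

**Step 6**
Reactants: 8 keto enal acid
Product: 9 allyl (1R,6aR)-3-formyl-4-oxo-1,2,4,5,6,6a-hexahydropentalene-1-carboxylate
Conditions: allyl bromide, KHCO3, DMF, rt
Reagents that add atoms: allyl bromide, C=CCBr
Why: carboxylate O-alkylation (SN2) masks the acid so that the next step cannot form a cyclic pseudo-ester with the neighbouring aldehyde.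

**Step 7**
Reactants: 9 allyl ester
Product: 10 allyl (1R,6aR)-3-(dimethoxymethyl)-4-oxo-1,2,4,5,6,6a-hexahydropentalene-1-carboxylate
Conditions: HC(OMe)3, MeOH, PPTS (cat.), rt
Reagents that add atoms: trimethyl orthoformate, COC(OC)OC; methanol, CO
Why: acid-catalysed acetalisation is selective for the aldehyde over the hindered cross-conjugated ketone and makes C1 a non-conjugating group, so the later diene is not electron-poor.

**Step 8**
Reactants: 10 keto acetal
Product: 11 allyl (1R,6aR)-3-(dimethoxymethyl)-4-methylidene-1,2,4,5,6,6a-hexahydropentalene-1-carboxylate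
Conditions: Ph3PCH3Br, KOtBu, THF, 0 °C
Reagents that add atoms: methylenetriphenylphosphorane, C=P(c1ccccc1)(c1ccccc1)c1ccccc1
Why: Wittig methylenation of the C10 ketone creates the s-cis-locked C8=C9–C10=C11 diene; the ylide is too weak a base to enolise the ester, so C14 is not epimerised.

**Step 9**
Reactants: 11 diene allyl ester
Product: 12 (1R,6aR)-3-(dimethoxymethyl)-4-methylidene-1,2,4,5,6,6a-hexahydropentalene-1-carboxylic acid (west fragment)
Conditions: Pd(PPh3)4 (5 mol %), morpholine, THF, rt; work-up at pH 4–5, used at once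
Reagents that add atoms: none
Why: Tsuji–Trost deallylation with zerovalent palladium frees the C22 acid under neutral conditions that leave acetal, diene and C14 intact.

**Step 10**
Reactants: 13 1-methylcyclopent-1-ene
Product: 15 5-oxohexanal, via ozonide 14 (not isolated)
Conditions: O3, CH2Cl2, −78 °C; PPh3, −78 °C → rt
Reagents that add atoms: ozone, [O-][O+]=O
Why: ozonolysis with reductive work-up opens the ring to the keto aldehyde (C2 aldehyde, C6 ketone); no stereocentre.

**Step 11**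
Reactants: 15 5-oxohexanal
Product: 17 (6R,7R)-6-hydroxy-7-methylnon-8-en-2-one, via borinate ester 16 (not isolated)
Conditions: (Z)-crotyl-B(Ipc)2 [Ipc from (+)-α-pinene], Et2O/THF, −78 °C; then aq. NaOH, H2O2, 0 °C → rt
Reagents that add atoms: (Z)-crotyldiisopinocampheylborane, C/C=C\CB([C@@H]1C[C@@H]2C[C@H]([C@H]1C)C2(C)C)[C@@H]1C[C@@H]2C[C@H]([C@H]1C)C2(C)C
Why: Brown (Z)-crotylboration of the aldehyde (the ketone is inert at −78 °C), where the chair transition state gives the syn C2-OH/C18-Me pair and the isopinocampheyl groups select the aldehyde face.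

**Step 12**
Reactants: 17 syn homoallylic alcohol
Product: 18 (6R,7R)-7-methyl-6-(triisopropylsilyloxy)non-8-en-2-one
Conditions: TIPSOTf, 2,6-lutidine, CH2Cl2, −78 °C
Reagents that add atoms: triisopropylsilyl triflate, CC(C)[Si](OS(=O)(=O)C(F)(F)F)(C(C)C)C(C)C
Why: silyl ether formation protects the C2 hydroxyl with a group that survives every step up to the last one.

**Step 13**
Reactants: 18 TIPS ether
Product: 20 (6R,7R)-8-hydroxy-7-methyl-6-(triisopropylsilyloxy)octan-2-one, via aldehyde 19 (not isolated)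
Conditions: OsO4 (2 mol %), NaIO4, 2,6-lutidine, dioxane/H2O, rt; extract; then NaBH(OAc)3, ClCH2CH2Cl, rt
Reagents that add atoms: osmium tetroxide, O=[Os](=O)(=O)=O (catalytic, reoxidised by sodium periodate, [Na+].[O-]I(=O)(=O)=O)
Why: Lemieux–Johnson cleavage of the vinyl group and aldehyde-selective borohydride reduction give the C19 alcohol without touching the ketone; the α-methyl aldehyde is reduced at once so C18 does not epimerise.

**Step 14**
Reactants: 20 primary alcohol
Product: 22 N-[(2R,3R)-2-methyl-7-oxo-3-(triisopropylsilyloxy)octyl]-2-nitrobenzenesulfonamide, via N-Boc sulfonamide 21 (not isolated)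
Conditions: NsNHBoc, PPh3, DIAD, THF, 0 °C → rt; concentrate; then TFA, CH2Cl2, 0 °C
Reagents that add atoms: N-Boc-2-nitrobenzenesulfonamide, CC(C)(C)OC(=O)NS(=O)(=O)c1ccccc1[N+](=O)[O-]
Why: Fukuyama–Mitsunobu alkylation puts nitrogen on C19 (primary carbon, no stereocentre) and acid removes the Boc group to leave the nosylamide N–H needed for ring E.

**Step 15**
Reactants: 22 nosylamide ketone
Product: 23 N-[(2R,3R)-6-chloro-2-methyl-7-oxo-3-(triisopropylsilyloxy)octyl]-2-nitrobenzenesulfonamide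
Conditions: SO2Cl2 (1.05 equiv), CH2Cl2, 0 °C
Reagents that add atoms: sulfuryl chloride, O=S(=O)(Cl)Cl
Why: electrophilic α-chlorination through the more substituted enol puts chlorine on C5 (minor C12 isomer removed by chromatography); the C5 configuration is irrelevant because C5 becomes planar in step 19.

**Step 16**
Reactants: 23 α-chloro ketone
Product: 24 N,O-bis(trimethylsilyl) C5=C6 enol silane of 23
Conditions: TMSOTf (2.2 equiv), Et3N, CH2Cl2, 0 °C; non-aqueous work-up
Reagents that add atoms: trimethylsilyl triflate, C[Si](C)(C)OS(=O)(=O)C(F)(F)F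
Why: soft enolisation towards the more acidic chlorine-bearing carbon gives the C5=C6 silyl enol ether (the sulfonamide is silylated as well).

**Step 17**
Reactants: 24 chloro enol silane
Product: 25 N-[(2R,3R)-6-chloro-6-(hydroxymethyl)-2-methyl-7-oxo-3-(triisopropylsilyloxy)octyl]-2-nitrobenzenesulfonamide (east fragment)
Conditions: aq. HCHO, Sc(OTf)3 (10 mol %), THF/H2O, rt
Reagents that add atoms: formaldehyde, C=O
Why: Lewis-acid-catalysed Mukaiyama aldol reaction with formaldehyde (hydroxymethylation) builds the tertiary chloride bearing C21H2OH without base, so neither epoxide nor retro-aldol products form; the C5 mixture is of no consequence.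

**Step 18**
Reactants: 12 west acid; 25 east alcohol
Product: 26 C22–O–C21 ester of 12 and 25
Conditions: EDC·HCl, DMAP (cat.), CH2Cl2, 0 °C → rt
Reagents that add atoms: none
Why: Steglich esterification joins the two fragments through an ester whose atoms all end up in the target (C22 ester, C21 oxygen); no stereocentre is formed.

**Step 19**
Reactants: 26 tethered chloro ketone diene
Product: 28 tetracyclic keto lactone cycloadduct, via oxyallyl zwitterion 27 (not isolated)
Conditions: Et3N (3 equiv), CF3CH2OH/(CF3)2CHOH (4:1), 0.003 M, 0 °C → rt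
Reagents that add atoms: none
Why: intramolecular (4+3) cycloaddition of an oxyallyl cation (Föhlisch conditions) with the s-cis diene closes ring C; the ester tether on the upper face of ring A forces C5 onto that face of C8 and points C21 towards C14, which sets both quaternary centres C5 and C8 and leaves the tetrasubstituted C9=C10 alkene.

**Step 20**
Reactants: 28 C6 ketone
Product: 29 C6 methylidene compound
Conditions: Ph3PCH3Br, KOtBu (excess), THF/toluene, 0 → 50 °C
Reagents that add atoms: methylenetriphenylphosphorane, C=P(c1ccccc1)(c1ccccc1)c1ccccc1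
Why: Wittig methylenation of the C6 ketone supplies C7; C5 is quaternary, so nothing adjacent can epimerise.

**Step 21**
Reactants: 29 exocyclic alkene
Product: 31 C7 primary alcohol with C6-H set, via B-alkyl-9-BBN adduct 30 (not isolated)
Conditions: 9-BBN, THF, 0 → 50 °C; then H2O2, aq. NaOAc, 0 °C
Reagents that add atoms: hydrogen peroxide, OO
Why: hydroboration–oxidation in which the bulky borane adds to the exocyclic alkene from the face away from the dimethoxymethyl group on C8 and the C4 chain, so hydrogen enters C6 on the lactone face and C7H2OH ends syn to C1, as the lactam bridge requires.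

**Step 22**
Reactants: 31 hydroxy nosylamide
Product: 32 N-nosyl nine-membered amine (ring E closed)
Conditions: PPh3, DIAD, toluene/THF, 0.002 M, rt → 50 °C
Reagents that add atoms: none
Why: intramolecular Fukuyama–Mitsunobu N-alkylation at high dilution forms the N–C7 bond with the acidic nosylamide as nucleophile; no stereocentre is touched.

**Step 23**
Reactants: 32 dimethyl acetal
Product: 33 C1 aldehyde
Conditions: aq. HCl (1 M), THF, rt
Reagents that add atoms: water, O
Why: acetal hydrolysis unmasks the C1 aldehyde only after C7 carries nitrogen, so no lactol with a C7 hydroxyl can form.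

**Step 24**
Reactants: 33 nosyl aldehyde
Product: 35 bridged carbinolamine (ring D closed), via amino aldehyde 34 (not isolated)
Conditions: PhSH, K2CO3, MeCN, rt
Reagents that add atoms: none
Why: nosyl cleavage by thiolate (Meisenheimer adduct, loss of SO2) frees the secondary amine, which adds at once to the neighbouring non-enolisable C1 aldehyde.

**Step 25**
Reactants: 35 carbinolamine
Product: 36 lactam lactone
Conditions: (n-Pr4N)RuO4 (5 mol %), N-methylmorpholine N-oxide, 4 Å MS, CH2Cl2, rt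
Reagents that add atoms: none
Why: Ley–Griffith oxidation of the carbinolamine gives the lactam; the hemiaminal stereocentre disappears.

**Step 26**
Reactants: 36 lactam lactone
Product: 38 C2 O-TIPS ether of the target, via hydroxy methyl ester 37 (not isolated)
Conditions: K2CO3 (0.2 equiv), MeOH, 0 °C; evaporate; then Ac2O, pyridine, DMAP (cat.), CH2Cl2, 0 °C → rt
Reagents that add atoms: methanol, CO; acetic anhydride, CC(=O)OC(C)=O
Why: base-catalysed methanolysis of the seven-membered lactone gives the C22 methyl ester and C21 alcohol, which is acetylated in the same flask before it can relactonise; a short reaction at 0 °C limits epimerisation at C14.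

**Step 27**
Reactants: 38 silyl ether
Product: 39 CNP0296366.1 (target)
Conditions: HF·pyridine, THF/pyridine, 0 °C → rt
Reagents that add atoms: none
Why: fluoride-mediated desilylation frees the C2 hydroxyl without affecting the ester, acetate or lactam.

## Compound list

1 | cyclopent-2-en-1-one | O=C1C=CCC1 | starting material
2 | tert-butyl(cyclopenta-1,4-dien-1-yloxy)dimethylsilane | CC(C)(C)[Si](C)(C)OC1=CCC=C1 | intermediate
3 | trans-2,3-dibromocyclopentan-1-one (racemic, not isolated) | O=C1CC[C@H](Br)[C@H]1Br | intermediate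
4 | 2-bromocyclopent-2-en-1-one | O=C1CCC=C1Br | intermediate
5 | endo-2-bromo-8-(tert-butyldimethylsilyloxy)tricyclo[5.2.1.0(2,6)]dec-8-en-3-one (cyclopentanone ring syn to the C8=C9 bridge, Br exo) | O=C1CC[C@H]2[C@]1(Br)[C@H]1C=C(O[Si](C)(C)C(C)(C)C)[C@@H]2C1 | intermediate
6 | TBS (1R,3R,3aS,6aR)-3a-bromo-3-[hydroperoxy(methoxy)methyl]-4-oxooctahydropentalene-1-carboxylate (not isolated) | O=C1CC[C@H]2[C@]1(Br)[C@@H](C(OC)OO)C[C@H]2C(=O)O[Si](C)(C)C(C)(C)C | intermediate
7 | (1R,3R,3aS,6aR)-3a-bromo-3-formyl-4-oxooctahydropentalene-1-carboxylic acid (CO2H, CHO and ring B cis on ring A) | O=C1CC[C@H]2[C@]1(Br)[C@@H](C=O)C[C@H]2C(=O)O | intermediate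
8 | (1R,6aR)-3-formyl-4-oxo-1,2,4,5,6,6a-hexahydropentalene-1-carboxylic acid | O=C1CC[C@H]2C1=C(C=O)C[C@H]2C(=O)O | intermediate
9 | allyl (1R,6aR)-3-formyl-4-oxo-1,2,4,5,6,6a-hexahydropentalene-1-carboxylate | O=C1CC[C@H]2C1=C(C=O)C[C@H]2C(=O)OCC=C | intermediate
10 | allyl (1R,6aR)-3-(dimethoxymethyl)-4-oxo-1,2,4,5,6,6a-hexahydropentalene-1-carboxylate | O=C1CC[C@H]2C1=C(C(OC)OC)C[C@H]2C(=O)OCC=C | intermediate
11 | allyl (1R,6aR)-3-(dimethoxymethyl)-4-methylidene-1,2,4,5,6,6a-hexahydropentalene-1-carboxylate | C=C1CC[C@H]2C1=C(C(OC)OC)C[C@H]2C(=O)OCC=C | intermediate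
12 | (1R,6aR)-3-(dimethoxymethyl)-4-methylidene-1,2,4,5,6,6a-hexahydropentalene-1-carboxylic acid (west fragment) | C=C1CC[C@H]2C1=C(C(OC)OC)C[C@H]2C(=O)O | intermediate
13 | 1-methylcyclopent-1-ene | CC1=CCCC1 | starting material
14 | 1-methyl-6,7,8-trioxabicyclo[3.2.1]octane (ozonide, racemic, not isolated) | CC12CCCC(OO1)O2 | intermediate
15 | 5-oxohexanal | CC(=O)CCCC=O | intermediate
16 | bis(isopinocampheyl)borinate of 17 (not isolated) | CC(=O)CCC[C@@H](OB([C@@H]1C[C@@H]2C[C@H]([C@H]1C)C2(C)C)[C@@H]1C[C@@H]2C[C@H]([C@H]1C)C2(C)C)[C@H](C)C=C | intermediate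
17 | (6R,7R)-6-hydroxy-7-methylnon-8-en-2-one | CC(=O)CCC[C@@H](O)[C@H](C)C=C | intermediate
18 | (6R,7R)-7-methyl-6-(triisopropylsilyloxy)non-8-en-2-one | CC(=O)CCC[C@@H](O[Si](C(C)C)(C(C)C)C(C)C)[C@H](C)C=C | intermediate
19 | (2S,3R)-2-methyl-7-oxo-3-(triisopropylsilyloxy)octanal (not isolated) | CC(=O)CCC[C@@H](O[Si](C(C)C)(C(C)C)C(C)C)[C@H](C)C=O | intermediate
20 | (6R,7R)-8-hydroxy-7-methyl-6-(triisopropylsilyloxy)octan-2-one | CC(=O)CCC[C@@H](O[Si](C(C)C)(C(C)C)C(C)C)[C@H](C)CO | intermediate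
21 | tert-butyl N-[(2R,3R)-2-methyl-7-oxo-3-(triisopropylsilyloxy)octyl]-N-(2-nitrophenylsulfonyl)carbamate (not isolated) | CC(=O)CCC[C@@H](O[Si](C(C)C)(C(C)C)C(C)C)[C@H](C)CN(C(=O)OC(C)(C)C)S(=O)(=O)c1ccccc1[N+](=O)[O-] | intermediate
22 | N-[(2R,3R)-2-methyl-7-oxo-3-(triisopropylsilyloxy)octyl]-2-nitrobenzenesulfonamide | CC(=O)CCC[C@@H](O[Si](C(C)C)(C(C)C)C(C)C)[C@H](C)CNS(=O)(=O)c1ccccc1[N+](=O)[O-] | intermediate
23 | N-[(2R,3R)-6-chloro-2-methyl-7-oxo-3-(triisopropylsilyloxy)octyl]-2-nitrobenzenesulfonamide (1:1 at C6 of the chain) | CC(=O)C(Cl)CC[C@@H](O[Si](C(C)C)(C(C)C)C(C)C)[C@H](C)CNS(=O)(=O)c1ccccc1[N+](=O)[O-] | intermediate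
24 | N-[(2R,3R)-6-chloro-2-methyl-3-(triisopropylsilyloxy)-7-(trimethylsilyloxy)oct-6-enyl]-N-(trimethylsilyl)-2-nitrobenzenesulfonamide (E/Z mixture) | CC(O[Si](C)(C)C)=C(Cl)CC[C@@H](O[Si](C(C)C)(C(C)C)C(C)C)[C@H](C)CN([Si](C)(C)C)S(=O)(=O)c1ccccc1[N+](=O)[O-] | intermediate
25 | N-[(2R,3R)-6-chloro-6-(hydroxymethyl)-2-methyl-7-oxo-3-(triisopropylsilyloxy)octyl]-2-nitrobenzenesulfonamide (east fragment, 1:1 at the chloro carbon) | CC(=O)C(Cl)(CO)CC[C@@H](O[Si](C(C)C)(C(C)C)C(C)C)[C@H](C)CNS(=O)(=O)c1ccccc1[N+](=O)[O-] | intermediate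
26 | ester of acid 12 with the primary hydroxyl of 25 (C22–O–C21 tether) | C=C1CC[C@H]2C1=C(C(OC)OC)C[C@H]2C(=O)OCC(Cl)(C(C)=O)CC[C@@H](O[Si](C(C)C)(C(C)C)C(C)C)[C@H](C)CNS(=O)(=O)c1ccccc1[N+](=O)[O-] | intermediate
27 | oxyallyl zwitterion (C5–C6–C12) derived from 26 (not isolated) | C=C1CC[C@H]2C1=C(C(OC)OC)C[C@H]2C(=O)OC[C+](C([O-])=C)CC[C@@H](O[Si](C(C)C)(C(C)C)C(C)C)[C@H](C)CNS(=O)(=O)c1ccccc1[N+](=O)[O-] | intermediate
28 | (4+3) cycloadduct: rings A, B, C and the C22(=O)–O–C21 lactone, C6 ketone, CH(OMe)2 on C8, C4–C19 chain (C2 OTIPS, C18 Me, C19 NHNs) on C5; C2, C5, C8, C14, C15, C18 as in the target | O=C1OC[C@]2(CC[C@@H](O[Si](C(C)C)(C(C)C)C(C)C)[C@H](C)CNS(=O)(=O)c3ccccc3[N+](=O)[O-])C(=O)CCC3=C4[C@H](CC3)[C@H]1C[C@@]42C(OC)OC | intermediate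
29 | C6 methylidene analogue of 28 | O=C1OC[C@]2(CC[C@@H](O[Si](C(C)C)(C(C)C)C(C)C)[C@H](C)CNS(=O)(=O)c3ccccc3[N+](=O)[O-])C(=C)CCC3=C4[C@H](CC3)[C@H]1C[C@@]42C(OC)OC | intermediate
30 | B-(C7)-alkyl-9-borabicyclo[3.3.1]nonane adduct of 29 (not isolated) | O=C1OC[C@]2(CC[C@@H](O[Si](C(C)C)(C(C)C)C(C)C)[C@H](C)CNS(=O)(=O)c3ccccc3[N+](=O)[O-])[C@@H](CB3C5CCCC3CCC5)CCC3=C4[C@H](CC3)[C@H]1C[C@@]42C(OC)OC | intermediate
31 | C7 primary alcohol (C6-H set, C7H2OH syn to C1) | O=C1OC[C@]2(CC[C@@H](O[Si](C(C)C)(C(C)C)C(C)C)[C@H](C)CNS(=O)(=O)c3ccccc3[N+](=O)[O-])[C@@H](CO)CCC3=C4[C@H](CC3)[C@H]1C[C@@]42C(OC)OC | intermediate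
32 | N-nosyl nine-membered amine (ring E closed through N–C7), C1 dimethyl acetal | O=C1OC[C@]23CC[C@@H](O[Si](C(C)C)(C(C)C)C(C)C)[C@H](C)CN(S(=O)(=O)c4ccccc4[N+](=O)[O-])C[C@H]2CCC2=C4[C@H](CC2)[C@H]1C[C@@]43C(OC)OC | intermediate
33 | C1 aldehyde of 32 | O=C1OC[C@]23CC[C@@H](O[Si](C(C)C)(C(C)C)C(C)C)[C@H](C)CN(S(=O)(=O)c4ccccc4[N+](=O)[O-])C[C@H]2CCC2=C4[C@H](CC2)[C@H]1C[C@@]43C=O | intermediate
34 | secondary amino aldehyde (not isolated) | O=C1OC[C@]23CC[C@@H](O[Si](C(C)C)(C(C)C)C(C)C)[C@H](C)CNC[C@H]2CCC2=C4[C@H](CC2)[C@H]1C[C@@]43C=O | intermediate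
35 | bridged carbinolamine N–C1H(OH) (ring D closed, epimers at C1) | O=C1OC[C@]23CC[C@@H](O[Si](C(C)C)(C(C)C)C(C)C)[C@H](C)CN4C[C@H]2CCC2=C5[C@H](CC2)[C@H]1C[C@@]53C4O | intermediate
36 | lactam lactone (rings A–E plus the C22–O–C21 lactone), C2 OTIPS | O=C1OC[C@]23CC[C@@H](O[Si](C(C)C)(C(C)C)C(C)C)[C@H](C)CN4C[C@H]2CCC2=C5[C@H](CC2)[C@H]1C[C@@]53C4=O | intermediate
37 | C22 methyl ester C21 alcohol, C2 OTIPS (not isolated) | COC(=O)[C@@H]1C[C@@]23C(=O)N4C[C@@H](CCC5=C2[C@@H]1CC5)[C@]3(CO)CC[C@@H](O[Si](C(C)C)(C(C)C)C(C)C)[C@H](C)C4 | intermediate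
38 | C2 O-triisopropylsilyl ether of the target | COC(=O)[C@@H]1C[C@@]23C(=O)N4C[C@@H](CCC5=C2[C@@H]1CC5)[C@]3(COC(C)=O)CC[C@@H](O[Si](C(C)C)(C(C)C)C(C)C)[C@H](C)C4 | intermediate
39 | CNP0296366.1 | COC(=O)[C@@H]1C[C@@]23C(=O)N4C[C@@H](CCC5=C2[C@@H]1CC5)[C@]3(COC(C)=O)CC[C@@H](O)[C@H](C)C4 | target

## Step count

Total steps: 27. Longest linear sequence: 18 steps (steps 1, 3–9, then 18–27; the east branch, steps 10–17 then 18–27, is equally long).

## Three steps most likely to fail, with fallbacks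

**Step 19, the tethered (4+3) cycloaddition.** The cation may be captured by solvent or by the sulfonamide, or the ester tether may be too strained. The fallback changes the cation precursor and the way it is ionised. It sets out from 26: TMSOTf/Et3N at −78 °C gives the N,O-bis(trimethylsilyl) 2-siloxyallyl chloride F1. AgBF4 in CH2Cl2/nitroethane at −78 °C ionises it to a siloxyallyl cation in an aprotic, base-free medium with the sulfonamide masked. Aqueous work-up returns to the route at 28.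

**Step 21, the facial selectivity of the hydroboration at C6.** If the wrong C6 epimer forms, C6 is set after ring D is closed, when it is a bridgehead and only one configuration is possible. The fallback sets out from 28. KN(SiMe3)2 and N-phenyltriflimide give the C6 enol triflate F2 (only C12 can enolise). Stille coupling with Bu3SnCH2OH (Pd(PPh3)4, LiCl) gives the allylic alcohol F3. Mitsunobu ring closure as in step 22 gives the unsaturated nosyl amine F4, aqueous HCl gives the aldehyde F5, and thiolate removal of the nosyl group gives the unsaturated carbinolamine F6. Oxidation with (n-Pr4N)RuO4 and N-methylmorpholine N-oxide gives the unsaturated lactam F7. Hydrogenation (H2, Pd/C) of the trisubstituted C6=C12 alkene from the exposed face, sparing the tetrasubstituted C9=C10 alkene, returns to the route at 36.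

**Step 22, the nine-membered Mitsunobu ring closure.** If it fails, the N–C7 bond is made by reductive amination instead. The fallback sets out from 31. PhSH/K2CO3 gives the primary amine F8. Dess–Martin oxidation of its trifluoroacetate salt gives the amino aldehyde F9, which is not isolated. NaBH(OAc)3 at high dilution cyclises it to the nine-membered secondary amine F10. Aqueous HCl then unmasks C1 and the route is rejoined at carbinolamine 35.

## Further compounds

F1 | step 19 | N,O-bis(trimethylsilyl) 2-siloxyallyl chloride derived from 26 | C=C1CC[C@H]2C1=C(C(OC)OC)C[C@H]2C(=O)OCC(Cl)(C(=C)O[Si](C)(C)C)CC[C@@H](O[Si](C(C)C)(C(C)C)C(C)C)[C@H](C)CN([Si](C)(C)C)S(=O)(=O)c1ccccc1[N+](=O)[O-]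
F2 | step 21 | C6 enol triflate (C6=C12) of 28 | O=C1OC[C@]2(CC[C@@H](O[Si](C(C)C)(C(C)C)C(C)C)[C@H](C)CNS(=O)(=O)c3ccccc3[N+](=O)[O-])C(OS(=O)(=O)C(F)(F)F)=CCC3=C4[C@H](CC3)[C@H]1C[C@@]42C(OC)OC
F3 | step 21 | allylic alcohol (C6=C12, C7H2OH) | O=C1OC[C@]2(CC[C@@H](O[Si](C(C)C)(C(C)C)C(C)C)[C@H](C)CNS(=O)(=O)c3ccccc3[N+](=O)[O-])C(CO)=CCC3=C4[C@H](CC3)[C@H]1C[C@@]42C(OC)OC
F4 | step 21 | unsaturated N-nosyl nine-membered amine (C6=C12), C1 acetal | O=C1OC[C@]23CC[C@@H](O[Si](C(C)C)(C(C)C)C(C)C)[C@H](C)CN(S(=O)(=O)c4ccccc4[N+](=O)[O-])CC2=CCC2=C4[C@H](CC2)[C@H]1C[C@@]43C(OC)OC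
F5 | step 21 | C1 aldehyde of F4 | O=C1OC[C@]23CC[C@@H](O[Si](C(C)C)(C(C)C)C(C)C)[C@H](C)CN(S(=O)(=O)c4ccccc4[N+](=O)[O-])CC2=CCC2=C4[C@H](CC2)[C@H]1C[C@@]43C=O
F6 | step 21 | unsaturated carbinolamine (C6=C12) | O=C1OC[C@]23CC[C@@H](O[Si](C(C)C)(C(C)C)C(C)C)[C@H](C)CN4CC2=CCC2=C5[C@H](CC2)[C@H]1C[C@@]53C4O
F7 | step 21 | unsaturated lactam lactone (C6=C12) | O=C1OC[C@]23CC[C@@H](O[Si](C(C)C)(C(C)C)C(C)C)[C@H](C)CN4CC2=CCC2=C5[C@H](CC2)[C@H]1C[C@@]53C4=O
F8 | step 22 | primary amine alcohol (nosyl removed from 31) | O=C1OC[C@]2(CC[C@@H](O[Si](C(C)C)(C(C)C)C(C)C)[C@H](C)CN)[C@@H](CO)CCC3=C4[C@H](CC3)[C@H]1C[C@@]42C(OC)OC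
F9 | step 22 | primary amino C7 aldehyde (as trifluoroacetate salt, not isolated) | O=C1OC[C@]2(CC[C@@H](O[Si](C(C)C)(C(C)C)C(C)C)[C@H](C)CN)[C@@H](C=O)CCC3=C4[C@H](CC3)[C@H]1C[C@@]42C(OC)OC
F10 | step 22 | nine-membered secondary amine, C1 dimethyl acetal | O=C1OC[C@]23CC[C@@H](O[Si](C(C)C)(C(C)C)C(C)C)[C@H](C)CNC[C@H]2CCC2=C4[C@H](CC2)[C@H]1C[C@@]43C(OC)OC
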